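**Plan**

- Cuts: the O7–CH3 bond and the three MOM-masked O–H bonds of ring B; the C6–CH2 and C8–CH2 prenyl bonds; the C3–CH2 prenyl bond; O1–C2 and C2–C3 of ring C.
- Enabling feature: in ring A, C6 sits next to C5–O and C8 next to C7–O, so each of these C-prenyl groups is the [3,3] image of a 1,1-dimethylallyl group on the neighbouring oxygen (O5, O7).
- Forward: ring A (phloroacetophenone) takes up both tertiary ethers as 1,1-dimethylpropargyl groups before ring C exists. The ring B acid is joined as an aryl ester, a Baker–Venkataraman shift makes C2–C3, the diketone is C-prenylated, and cyclodehydration closes ring C at O1–C2.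
- Endgame: semihydrogenation unmasks the bis(1,1-dimethylallyl) ether, the double Claisen rearrangement moves both groups to C6 and C8, then 7-O-methylation and MOM removal.
- Stereochemistry: the target has no stereocentre and no stereogenic double bond; the transient stereocentres in 10, 11, 14 and 16 are erased within the route.

Key step: step 9

Remark: the hydrogen-bonded 5-OH of a finished flavone is not expected to accept a tertiary allyl or propargyl electrophile. Both tertiary ethers are therefore installed on the acetophenone, where one ortho hydroxyl is always free of the chelate, and are carried as the more robust propargyl ethers until just before the rearrangement. 3-Chloro-3-methylbut-1-yne is taken as commercially available.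

**Route**

Step 1
Reactants: 1 2,4,6-trihydroxyacetophenone; 2 3-chloro-3-methylbut-1-yne
Product: 3 1-[2-hydroxy-4,6-bis(2-methylbut-3-yn-2-yloxy)phenyl]ethanone
Conditions: 2 (2.4 equiv), DBU (2.6 equiv), CuCl2·2H2O (1 mol%), MeCN, −5 °C to rt
Reagents that add atoms: none
Why: Copper-catalysed propargylic etherification (divalent copper chloride and DBU, through a copper allenylidene) should alkylate the para hydroxyl and the one ortho hydroxyl that is not tied to the acetyl group by a hydrogen bond, leaving the chelated hydroxyl free for the later ester.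

Step 2
Reactants: 4 2,4,5-trihydroxybenzaldehyde
Product: 5 2,4,5-tris(methoxymethoxy)benzaldehyde
Conditions: MOMCl (4 equiv), i-Pr2NEt, DMF, 0 °C to rt, argon
Reagents that add atoms: chloromethyl methyl ether (MOMCl), COCCl
Why: O-alkylation of the three phenols with the reactive α-chloro ether under amine base gives MOM acetals that tolerate the basic, reductive and thermal steps ahead and leave under mild acid.

Step 3
Reactants: 5 2,4,5-tris(methoxymethoxy)benzaldehyde
Product: 6 2,4,5-tris(methoxymethoxy)benzoic acid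
Conditions: NaClO2, NaH2PO4, 2-methylbut-2-ene, t-BuOH/H2O, rt
Reagents that add atoms: sodium chlorite, [Na+].[O-]Cl=O
Why: Pinnick oxidation converts the aldehyde to the acid at buffered pH, with the alkene scavenging HOCl so that the electron-rich ring and the MOM ethers are not attacked.

Step 4
Reactants: 3 1-[2-hydroxy-4,6-bis(2-methylbut-3-yn-2-yloxy)phenyl]ethanone; 6 2,4,5-tris(methoxymethoxy)benzoic acid
Product: 7 2-acetyl-3,5-bis(2-methylbut-3-yn-2-yloxy)phenyl 2,4,5-tris(methoxymethoxy)benzoate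
Conditions: EDC·HCl, DMAP, CH2Cl2, rt
Reagents that add atoms: none
Why: Steglich esterification acylates the remaining chelated phenol through the acylpyridinium species and avoids an acid chloride, whose preparation would endanger the MOM ethers.

Step 5
Reactants: 7 2-acetyl-3,5-bis(2-methylbut-3-yn-2-yloxy)phenyl 2,4,5-tris(methoxymethoxy)benzoate
Product: 8 1-[2-hydroxy-4,6-bis(2-methylbut-3-yn-2-yloxy)phenyl]-3-[2,4,5-tris(methoxymethoxy)phenyl]propane-1,3-dione
Conditions: LiN(SiMe3)2 (3 equiv), THF, −78 °C to 0 °C; aqueous NH4Cl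
Reagents that add atoms: none
Why: Baker–Venkataraman rearrangement, in which the lithium enolate of the acetyl group attacks the neighbouring aryl ester and the O-to-C acyl shift forms the future C2–C3 bond of ring C.

Step 6
Reactants: 8 1-[2-hydroxy-4,6-bis(2-methylbut-3-yn-2-yloxy)phenyl]-3-[2,4,5-tris(methoxymethoxy)phenyl]propane-1,3-dione; 9 1-bromo-3-methylbut-2-ene (prenyl bromide)
Product: 10 1-[2-hydroxy-4,6-bis(2-methylbut-3-yn-2-yloxy)phenyl]-2-(3-methylbut-2-enyl)-3-[2,4,5-tris(methoxymethoxy)phenyl]propane-1,3-dione (racemic)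
Conditions: 9 (1.1 equiv), K2CO3, acetone, rt
Reagents that add atoms: none
Why: C-alkylation of the 1,3-diketone anion (the most acidic site) with the soft allylic bromide under weak base installs the future 3-prenyl group, and the new stereocentre forms as a racemate that is removed in step 7.

Step 7
Reactants: 10 1-[2-hydroxy-4,6-bis(2-methylbut-3-yn-2-yloxy)phenyl]-2-(3-methylbut-2-enyl)-3-[2,4,5-tris(methoxymethoxy)phenyl]propane-1,3-dione
Product: 12 5,7-bis(2-methylbut-3-yn-2-yloxy)-3-(3-methylbut-2-enyl)-2-[2,4,5-tris(methoxymethoxy)phenyl]chromen-4-one, via hemiketal 11 (not isolated)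
Conditions: PPTS (0.2 equiv), 4 Å molecular sieves, PhMe, 60 °C
Reagents that add atoms: none
Why: Acid-catalysed cyclodehydration of an o-hydroxyaryl 1,3-diketone (the closing stage of the Baker–Venkataraman flavone synthesis), in which the phenol adds to the ring B ketone and water leaves through an aryl- and oxygen-stabilised oxocarbenium ion, with the weak acid PPTS in a non-nucleophilic solvent chosen to spare the MOM and tertiary propargyl ethers.

Step 8
Reactants: 12 5,7-bis(2-methylbut-3-yn-2-yloxy)-3-(3-methylbut-2-enyl)-2-[2,4,5-tris(methoxymethoxy)phenyl]chromen-4-one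
Product: 13 5,7-bis(2-methylbut-3-en-2-yloxy)-3-(3-methylbut-2-enyl)-2-[2,4,5-tris(methoxymethoxy)phenyl]chromen-4-one
Conditions: H2 (1 atm), Pd/CaCO3 poisoned with Pb(OAc)2 (Lindlar catalyst), quinoline, EtOAc, rt
Reagents that add atoms: none
Why: Lindlar semihydrogenation should stop both terminal alkynes at the alkene, while the trisubstituted prenyl alkene and the tetrasubstituted conjugated C2=C3 bond are not reduced on the poisoned catalyst.

Step 9
Reactants: 13 5,7-bis(2-methylbut-3-en-2-yloxy)-3-(3-methylbut-2-enyl)-2-[2,4,5-tris(methoxymethoxy)phenyl]chromen-4-one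
Product: 17 5,7-dihydroxy-3,6,8-tris(3-methylbut-2-enyl)-2-[2,4,5-tris(methoxymethoxy)phenyl]chromen-4-one, via C6 dienone 14 (not isolated), via 6-prenyl 5-phenol 15 (not isolated), via C8 dienone 16 (not isolated)
Conditions: Eu(fod)3 (fod = 6,6,7,7,8,8,8-heptafluoro-2,2-dimethyloctane-3,5-dionate; 10 mol%), PhMe, 60 °C, then 100 °C
Reagents that add atoms: none
Why: Two consecutive aromatic Claisen rearrangements, each a concerted [3,3]-sigmatropic shift through a chair-like six-membered transition state, break an O–CMe2 bond, form an aryl C–CH2 bond and by allyl inversion turn the tertiary ether carbon into the CMe2 end of a linear prenyl group; the ortho-dienones 14 and 16 re-aromatise by enolisation. The closest known reaction type is the thermal or Eu(fod)3-promoted Claisen rearrangement of 1,1-dimethylallyl aryl ethers of flavonoids, coumarins and xanthones. No ring is closed and no stereocentre survives, since C6 of 14 and C8 of 16 become planar on enolisation. The step needs site selectivity of the O7 group between C6 and C8 and the right order of the two shifts. Trivalent europium chelated between the C4 carbonyl and O5 should accelerate the O5 shift at 60 °C, and that group can only reach C6 because its other ortho carbon is the ring-fusion atom C4a. Once 15 has formed, C8 is the only free ortho position for the O7 group, in line with the known C8 preference of 7-allyloxychromones, and the new 5-OH is held in a hydrogen bond to C4=O.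

Step 10
Reactants: 17 5,7-dihydroxy-3,6,8-tris(3-methylbut-2-enyl)-2-[2,4,5-tris(methoxymethoxy)phenyl]chromen-4-one
Product: 18 5-hydroxy-7-methoxy-3,6,8-tris(3-methylbut-2-enyl)-2-[2,4,5-tris(methoxymethoxy)phenyl]chromen-4-one
Conditions: MeI (1.2 equiv), K2CO3, acetone, rt
Reagents that add atoms: iodomethane, CI
Why: Williamson methylation under weak base should be selective for the acidic non-chelated 7-hydroxyl, because the 5-hydroxyl is locked in the hydrogen bond to the C4 carbonyl and is not alkylated under these conditions.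

Step 11
Reactants: 18 5-hydroxy-7-methoxy-3,6,8-tris(3-methylbut-2-enyl)-2-[2,4,5-tris(methoxymethoxy)phenyl]chromen-4-one
Product: 19 5-hydroxy-7-methoxy-3,6,8-tris(3-methylbut-2-enyl)-2-(2,4,5-trihydroxyphenyl)chromen-4-one
Conditions: HCl (3 M aqueous), MeOH, 40 °C, argon
Reagents that add atoms: none
Why: Acid-catalysed acetal exchange with methanol removes the three MOM ethers, and since the only hydroxyl beside a prenyl group on ring A is the chelated, weakly nucleophilic 5-OH, acid-induced chroman formation is not expected under these mild conditions.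

**Compound list**

1 | 2,4,6-trihydroxyacetophenone | CC(=O)c1c(O)cc(O)cc1O | starting material
2 | 3-chloro-3-methylbut-1-yne | C#CC(C)(C)Cl | starting material
3 | 1-[2-hydroxy-4,6-bis(2-methylbut-3-yn-2-yloxy)phenyl]ethanone | CC(=O)c1c(O)cc(OC(C)(C)C#C)cc1OC(C)(C)C#C | intermediate
4 | 2,4,5-trihydroxybenzaldehyde | O=Cc1cc(O)c(O)cc1O | starting material
5 | 2,4,5-tris(methoxymethoxy)benzaldehyde | O=Cc1cc(OCOC)c(OCOC)cc1OCOC | intermediate
6 | 2,4,5-tris(methoxymethoxy)benzoic acid | OC(=O)c1cc(OCOC)c(OCOC)cc1OCOC | intermediate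
7 | 2-acetyl-3,5-bis(2-methylbut-3-yn-2-yloxy)phenyl 2,4,5-tris(methoxymethoxy)benzoate | CC(=O)c1c(OC(=O)c2cc(OCOC)c(OCOC)cc2OCOC)cc(OC(C)(C)C#C)cc1OC(C)(C)C#C | intermediate
8 | 1-[2-hydroxy-4,6-bis(2-methylbut-3-yn-2-yloxy)phenyl]-3-[2,4,5-tris(methoxymethoxy)phenyl]propane-1,3-dione | O=C(CC(=O)c1cc(OCOC)c(OCOC)cc1OCOC)c1c(O)cc(OC(C)(C)C#C)cc1OC(C)(C)C#C | intermediate
9 | 1-bromo-3-methylbut-2-ene (prenyl bromide) | CC(C)=CCBr | starting material
10 | 1-[2-hydroxy-4,6-bis(2-methylbut-3-yn-2-yloxy)phenyl]-2-(3-methylbut-2-enyl)-3-[2,4,5-tris(methoxymethoxy)phenyl]propane-1,3-dione (racemic) | O=C(C(CC=C(C)C)C(=O)c1cc(OCOC)c(OCOC)cc1OCOC)c1c(O)cc(OC(C)(C)C#C)cc1OC(C)(C)C#C | intermediate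
11 | 2-hydroxy-5,7-bis(2-methylbut-3-yn-2-yloxy)-3-(3-methylbut-2-enyl)-2-[2,4,5-tris(methoxymethoxy)phenyl]chroman-4-one (hemiketal, mixture of diastereomers, not isolated) | C#CC(C)(C)Oc1cc(OC(C)(C)C#C)c2C(=O)C(CC=C(C)C)C(O)(c3cc(OCOC)c(OCOC)cc3OCOC)Oc2c1 | intermediate
12 | 5,7-bis(2-methylbut-3-yn-2-yloxy)-3-(3-methylbut-2-enyl)-2-[2,4,5-tris(methoxymethoxy)phenyl]chromen-4-one | C#CC(C)(C)Oc1cc(OC(C)(C)C#C)c2c(=O)c(CC=C(C)C)c(-c3cc(OCOC)c(OCOC)cc3OCOC)oc2c1 | intermediate
13 | 5,7-bis(2-methylbut-3-en-2-yloxy)-3-(3-methylbut-2-enyl)-2-[2,4,5-tris(methoxymethoxy)phenyl]chromen-4-one | C=CC(C)(C)Oc1cc(OC(C)(C)C=C)c2c(=O)c(CC=C(C)C)c(-c3cc(OCOC)c(OCOC)cc3OCOC)oc2c1 | intermediate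
14 | 7-(2-methylbut-3-en-2-yloxy)-3,6-bis(3-methylbut-2-enyl)-2-[2,4,5-tris(methoxymethoxy)phenyl]-6H-chromene-4,5-dione (racemic, not isolated) | C=CC(C)(C)OC1=CC2=C(C(=O)C1CC=C(C)C)C(=O)C(CC=C(C)C)=C(c1cc(OCOC)c(OCOC)cc1OCOC)O2 | intermediate
15 | 5-hydroxy-7-(2-methylbut-3-en-2-yloxy)-3,6-bis(3-methylbut-2-enyl)-2-[2,4,5-tris(methoxymethoxy)phenyl]chromen-4-one (not isolated) | C=CC(C)(C)Oc1cc2oc(-c3cc(OCOC)c(OCOC)cc3OCOC)c(CC=C(C)C)c(=O)c2c(O)c1CC=C(C)C | intermediate
16 | 5-hydroxy-3,6,8-tris(3-methylbut-2-enyl)-2-[2,4,5-tris(methoxymethoxy)phenyl]-8H-chromene-4,7-dione (racemic, not isolated) | O=C1C(CC=C(C)C)=C(O)C2=C(OC(c3cc(OCOC)c(OCOC)cc3OCOC)=C(CC=C(C)C)C2=O)C1CC=C(C)C | intermediate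
17 | 5,7-dihydroxy-3,6,8-tris(3-methylbut-2-enyl)-2-[2,4,5-tris(methoxymethoxy)phenyl]chromen-4-one | Oc1c(CC=C(C)C)c(O)c2c(=O)c(CC=C(C)C)c(-c3cc(OCOC)c(OCOC)cc3OCOC)oc2c1CC=C(C)C | intermediate
18 | 5-hydroxy-7-methoxy-3,6,8-tris(3-methylbut-2-enyl)-2-[2,4,5-tris(methoxymethoxy)phenyl]chromen-4-one | COc1c(CC=C(C)C)c(O)c2c(=O)c(CC=C(C)C)c(-c3cc(OCOC)c(OCOC)cc3OCOC)oc2c1CC=C(C)C | intermediate
19 | 5-hydroxy-7-methoxy-3,6,8-tris(3-methylbut-2-enyl)-2-(2,4,5-trihydroxyphenyl)chromen-4-one | COc1c(CC=C(C)C)c(O)c2c(=O)c(CC=C(C)C)c(-c3cc(O)c(O)cc3O)oc2c1CC=C(C)C | target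

**Count**

Total steps: 11. Longest linear sequence: 10 steps (steps 2 to 11, from 2,4,5-trihydroxybenzaldehyde 4).

**Steps most likely to fail**

Step 9 (double Claisen rearrangement). The tertiary allyl–oxygen bonds may ionise under the Lewis acid with loss of the C5 unit. Alternatively the O7 group may move to C6 before the O5 group has shifted; the O5 group can then reach only C8, by a Claisen–Cope sequence, and would arrive as a reverse prenyl group. The fallback drops the sigmatropic step and prenylates the phloroglucinol ring directly, a known reaction of acylphloroglucinols. It sets out from 1 and 9 and returns to the route at 18.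
- 1 is C-prenylated twice with 9 in aqueous KOH at 0 °C to give 1-[2,4,6-trihydroxy-3,5-bis(3-methylbut-2-enyl)phenyl]ethanone F1.
- The non-chelated 4-hydroxyl is methylated (MeI, 1 equiv, K2CO3, acetone) to 1-[2,6-dihydroxy-4-methoxy-3,5-bis(3-methylbut-2-enyl)phenyl]ethanone F2.
- One of the two equivalent hydroxyls is esterified with 6 (EDC·HCl, DMAP) to 2-acetyl-3-hydroxy-5-methoxy-4,6-bis(3-methylbut-2-enyl)phenyl 2,4,5-tris(methoxymethoxy)benzoate F3.
- Baker–Venkataraman rearrangement (LiN(SiMe3)2, THF) should give 1-[2,6-dihydroxy-4-methoxy-3,5-bis(3-methylbut-2-enyl)phenyl]-3-[2,4,5-tris(methoxymethoxy)phenyl]propane-1,3-dione F4.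
- C-prenylation with 9 (K2CO3, acetone) gives 1-[2,6-dihydroxy-4-methoxy-3,5-bis(3-methylbut-2-enyl)phenyl]-2-(3-methylbut-2-enyl)-3-[2,4,5-tris(methoxymethoxy)phenyl]propane-1,3-dione F5.
- PPTS-mediated cyclodehydration of F5 onto either of the two equivalent hydroxyls should deliver 18, which enters step 11.

Step 7 (cyclodehydration). The acid needed for dehydration may strip MOM ethers in part, or the reaction may stall at the hemiketal. The fallback turns the protecting-group loss into a planned event. It sets out from 10 and returns at 12.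
- TsOH·H2O in MeOH/THF at 50 °C should close ring C and cleave all three MOM ethers, giving 5,7-bis(2-methylbut-3-yn-2-yloxy)-3-(3-methylbut-2-enyl)-2-(2,4,5-trihydroxyphenyl)chromen-4-one F6; the tertiary propargyl ethers are expected to resist dilute protic acid.
- Re-protection (MOMCl, i-Pr2NEt, CH2Cl2, argon) then gives 12.

Step 6 (C-prenylation of the diketone). O-alkylation of the enol or of the phenol, or a second C-alkylation, may compete. The fallback introduces the side chain before the diketone exists. It sets out from 3 and returns at 10.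
- The polyanion of 3 (LiN(i-Pr)2, 4.2 equiv, THF, −78 °C) is alkylated at the acetyl carbon with 9 (1.0 equiv) to give 1-[2-hydroxy-4,6-bis(2-methylbut-3-yn-2-yloxy)phenyl]-5-methylhex-4-en-1-one F7.
- Steglich esterification with 6 gives 2-(5-methylhex-4-enoyl)-3,5-bis(2-methylbut-3-yn-2-yloxy)phenyl 2,4,5-tris(methoxymethoxy)benzoate F8.
- Baker–Venkataraman rearrangement of F8 (LiN(SiMe3)2, THF) gives 10 directly.

**Further compounds**

F1 | step 9 | 1-[2,4,6-trihydroxy-3,5-bis(3-methylbut-2-enyl)phenyl]ethanone | CC(=O)c1c(O)c(CC=C(C)C)c(O)c(CC=C(C)C)c1O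
F2 | step 9 | 1-[2,6-dihydroxy-4-methoxy-3,5-bis(3-methylbut-2-enyl)phenyl]ethanone | CC(=O)c1c(O)c(CC=C(C)C)c(OC)c(CC=C(C)C)c1O
F3 | step 9 | 2-acetyl-3-hydroxy-5-methoxy-4,6-bis(3-methylbut-2-enyl)phenyl 2,4,5-tris(methoxymethoxy)benzoate | CC(=O)c1c(O)c(CC=C(C)C)c(OC)c(CC=C(C)C)c1OC(=O)c1cc(OCOC)c(OCOC)cc1OCOC
F4 | step 9 | 1-[2,6-dihydroxy-4-methoxy-3,5-bis(3-methylbut-2-enyl)phenyl]-3-[2,4,5-tris(methoxymethoxy)phenyl]propane-1,3-dione | O=C(CC(=O)c1cc(OCOC)c(OCOC)cc1OCOC)c1c(O)c(CC=C(C)C)c(OC)c(CC=C(C)C)c1O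
F5 | step 9 | 1-[2,6-dihydroxy-4-methoxy-3,5-bis(3-methylbut-2-enyl)phenyl]-2-(3-methylbut-2-enyl)-3-[2,4,5-tris(methoxymethoxy)phenyl]propane-1,3-dione (racemic) | O=C(C(CC=C(C)C)C(=O)c1cc(OCOC)c(OCOC)cc1OCOC)c1c(O)c(CC=C(C)C)c(OC)c(CC=C(C)C)c1O
F6 | step 7 | 5,7-bis(2-methylbut-3-yn-2-yloxy)-3-(3-methylbut-2-enyl)-2-(2,4,5-trihydroxyphenyl)chromen-4-one | C#CC(C)(C)Oc1cc(OC(C)(C)C#C)c2c(=O)c(CC=C(C)C)c(-c3cc(O)c(O)cc3O)oc2c1
F7 | step 6 | 1-[2-hydroxy-4,6-bis(2-methylbut-3-yn-2-yloxy)phenyl]-5-methylhex-4-en-1-one | CC(C)=CCCC(=O)c1c(O)cc(OC(C)(C)C#C)cc1OC(C)(C)C#C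
F8 | step 6 | 2-(5-methylhex-4-enoyl)-3,5-bis(2-methylbut-3-yn-2-yloxy)phenyl 2,4,5-tris(methoxymethoxy)benzoate | CC(C)=CCCC(=O)c1c(OC(=O)c2cc(OCOC)c(OCOC)cc2OCOC)cc(OC(C)(C)C#C)cc1OC(C)(C)C#C
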